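**Plan**

1. Retrosynthesis: the acid is taken back to its methyl ester; the ring is then cut at two bonds at once, the ether bond O1–C6 and the ring olefin C4=C5. This gives a β-hydroxy aldehyde (O1, C2–C4 and the acrylate) and a 1-substituted vinylphosphonium salt (C6, C5 and the C16 side chain).
2. Enabling feature: in the 3,6-dihydro-2H-pyran ring, O1 stands β to C4 (aldol pattern O1–C2–C3–C4), and C6H2–C5(alkyl)= is a two-carbon unit with its CH2 on oxygen. This is the imprint of alkoxide conjugate addition to CH2=C(R)PPh3+ followed by an intramolecular Wittig reaction.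
3. C6, C5 and the side chain together are the skeleton of (5E,9E)-farnesylacetone (C6 its methyl, C5 its carbonyl carbon), so both chain E olefins are bought in. The salt arises via the kinetic enol triflate and Pd-catalysed C–P coupling.
4. The hydroxy aldehyde arises from an asymmetric Morita–Baylis–Hillman adduct of 3-silyloxypropanal by ester exchange, desilylation and selective oxidation of the primary alcohol.
5. Forward order: both fragments in parallel; the only ring closes in the fragment union; saponification ends the route.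
6. Stereochemistry: the single stereocentre C2 (R) is set by the β-isocupreidine-catalysed Morita–Baylis–Hillman reaction and is never again a reacting atom; the ring olefin is cis by ring constraint.

Key step: step 7

Remark on the chemistry: (5E,9E)-farnesylacetone is assumed to be used as the geometrically pure commercial isomer; 3-[(tert-butyldimethylsilyl)oxy]propanal, hexafluoroisopropyl acrylate and β-isocupreidine are taken as purchasable.

**Route**

Step 1
Reactants: 1 (5E,9E)-6,10,14-trimethylpentadeca-5,9,13-trien-2-one ((E,E)-farnesylacetone)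
Product: 3 (5E,9E)-6,10,14-trimethylpentadeca-1,5,9,13-tetraen-2-yl trifluoromethanesulfonate, via lithium enolate 2 (not isolated)
Conditions: LiN(iPr)2 (1.1 equiv), THF, −78 °C; PhNTf2, −78 → 0 °C; aq. NH4Cl
Reagents that add atoms: N-phenylbis(trifluoromethanesulfonimide), O=S(=O)(N(c1ccccc1)S(=O)(=O)C(F)(F)F)C(F)(F)F
Why: Kinetic deprotonation with the hindered amide base at −78 °C takes place at the methyl group of the methyl ketone, and O-triflation of the terminal lithium enolate 2 fixes it as the 1-alken-2-yl triflate (regioselective enol triflate formation), the three chain olefins being inert.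

Step 2
Reactants: 3 (5E,9E)-6,10,14-trimethylpentadeca-1,5,9,13-tetraen-2-yl trifluoromethanesulfonate
Product: 4 triphenyl[(5E,9E)-6,10,14-trimethylpentadeca-1,5,9,13-tetraen-2-yl]phosphonium trifluoromethanesulfonate
Conditions: PPh3 (1.05 equiv), Pd(PPh3)4 (3 mol %), THF, 65 °C
Reagents that add atoms: triphenylphosphine, c1ccc(cc1)P(c1ccccc1)c1ccccc1
Why: Palladium-catalysed C–P coupling: oxidative addition of the vinyl C–OTf bond to zerovalent palladium and C–P reductive elimination give the 1-substituted vinylphosphonium salt, a known route from enol triflates, with all atoms of 3 and PPh3 retained (triflate as counter-ion).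

Step 3
Reactants: 5 3-[(tert-butyldimethylsilyl)oxy]propanal; 6 1,1,1,3,3,3-hexafluoropropan-2-yl prop-2-enoate
Product: 7 1,1,1,3,3,3-hexafluoropropan-2-yl (3R)-5-[(tert-butyldimethylsilyl)oxy]-3-hydroxy-2-methylidenepentanoate
Conditions: β-isocupreidine (10 mol %), DMF, −55 °C
Reagents that add atoms: none
Why: β-Isocupreidine-catalysed asymmetric Morita–Baylis–Hillman reaction: the quinuclidine nitrogen adds to the activated acrylate 6, the ammonium enolate adds to aldehyde 5, and the catalyst's phenolic OH, hydrogen-bonded to the aldolate oxygen, should let only the betaine with (R) configuration at the new carbinol centre reach the geometry for proton transfer and elimination, so that C3 (the later ring C2) is set as R; all atoms of 5 and 6 are retained.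

Step 4
Reactants: 7 1,1,1,3,3,3-hexafluoropropan-2-yl (3R)-5-[(tert-butyldimethylsilyl)oxy]-3-hydroxy-2-methylidenepentanoate
Product: 8 methyl (3R)-5-[(tert-butyldimethylsilyl)oxy]-3-hydroxy-2-methylidenepentanoate
Conditions: MeOH, Et3N (cat.), 0 °C → rt
Reagents that add atoms: methanol, CO
Why: Amine-catalysed transesterification: the hexafluoroisopropyl ester is an activated ester that methanol displaces under conditions too mild to touch the silyl ether or to add methanol to the acrylate, and the stereocentre is not involved.

Step 5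
Reactants: 8 methyl (3R)-5-[(tert-butyldimethylsilyl)oxy]-3-hydroxy-2-methylidenepentanoate
Product: 9 methyl (3R)-3,5-dihydroxy-2-methylidenepentanoate
Conditions: HF·pyridine, pyridine, THF, 0 °C → rt
Reagents that add atoms: none
Why: Fluoride-mediated desilylation: buffered HF·pyridine cleaves the primary TBS ether through the strong Si–F bond without acid- or base-induced lactonisation, oxa-Michael closure or epimerisation.

Step 6
Reactants: 9 methyl (3R)-3,5-dihydroxy-2-methylidenepentanoate
Product: 10 methyl (3R)-3-hydroxy-2-methylidene-5-oxopentanoate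
Conditions: TEMPO (10 mol %), PhI(OAc)2 (1.1 equiv), CH2Cl2, 0 °C → rt; aq. NaHCO3 wash; used crude
Reagents that add atoms: none
Why: TEMPO/PhI(OAc)2 oxidation: the oxoammonium ion oxidises the unhindered primary alcohol much faster than the hindered, electron-poor secondary allylic one and, without water, stops at the aldehyde; the β-hydroxy aldehyde is used at once.

Step 7
Reactants: 10 methyl (3R)-3-hydroxy-2-methylidene-5-oxopentanoate; 4 triphenyl[(5E,9E)-6,10,14-trimethylpentadeca-1,5,9,13-tetraen-2-yl]phosphonium trifluoromethanesulfonate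
Product: 14 methyl 2-[(2R)-5-[(3E,7E)-4,8,12-trimethyltrideca-3,7,11-trien-1-yl]-3,6-dihydro-2H-pyran-2-yl]prop-2-enoate, via sodium alkoxide 11 (not isolated), via phosphorus ylide 12 (not isolated), via oxaphosphetane 13 (not isolated)
Conditions: 4 (1.2 equiv), NaH (1.05 equiv), THF, −20 °C → rt
Reagents that add atoms: none
Why: NaH converts the hydroxyl of 10 into alkoxide 11, which adds to the unsubstituted β-carbon of the cationic vinylphosphonium salt 4 (oxa-Michael addition, forming O1–C6) to give the non-stabilised ylide 12; its carbanionic carbon C5 then attacks the tethered aldehyde carbon C4, and oxaphosphetane 13 collapses to the ring olefin C4=C5 with loss of Ph3P=O (intramolecular Wittig reaction). The closest known reaction type is the Schweizer annulation of hydroxy carbonyl compounds with vinylphosphonium salts, which gives 2H-chromenes from salicylaldehydes and 2,5-dihydrofurans from α-hydroxy ketones. The dihydropyran ring closes in the Wittig stage by 6-exo-trig attack of the ylide carbon on the aldehyde, and the cis-fused oxaphosphetane can only deliver the endocyclic cis olefin. No stereocentre is created in the product (the two ring-fusion centres of 13 vanish on cycloreversion), and C2 is carried through unchanged because no bond to it is made or broken. The step needs chemoselectivity and regiocontrol: the phosphonium-activated terminal CH2 of 4 is a far better acceptor than the α-branched acrylate, the aldehyde is far more electrophilic than the ester towards the ylide, and the side chain must sit on C5 because it is the α-substituent of the phosphonium salt. Low temperature and the presence of 4 while the alkoxide forms should let conjugate addition outrun retro-aldol cleavage or dehydration of the β-hydroxy aldehyde.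

Step 8
Reactants: 14 methyl 2-[(2R)-5-[(3E,7E)-4,8,12-trimethyltrideca-3,7,11-trien-1-yl]-3,6-dihydro-2H-pyran-2-yl]prop-2-enoate
Product: 16 2-[(2R)-5-[(3E,7E)-4,8,12-trimethyltrideca-3,7,11-trien-1-yl]-3,6-dihydro-2H-pyran-2-yl]prop-2-enoic acid, via lithium carboxylate 15 (not isolated)
Conditions: LiOH, THF–H2O, 0 °C → rt; then 1 M HCl to pH 3, 0 °C
Reagents that add atoms: lithium hydroxide, [Li+].[OH-]
Why: Saponification of the methyl ester (acyl–oxygen cleavage by hydroxide) followed by mild acidification; the α-branched acrylate is a poor acceptor for hydroxide at this temperature and the C2 hydrogen is not α to a carbonyl, so the stereocentre and the olefins should survive.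

**Compound list**

1 | (5E,9E)-6,10,14-trimethylpentadeca-5,9,13-trien-2-one | CC(=O)CC/C=C(\C)CC/C=C(\C)CCC=C(C)C | starting material
2 | lithium (5E,9E)-6,10,14-trimethylpentadeca-1,5,9,13-tetraen-2-olate | [Li+].[O-]C(=C)CC/C=C(\C)CC/C=C(\C)CCC=C(C)C | intermediate
3 | (5E,9E)-6,10,14-trimethylpentadeca-1,5,9,13-tetraen-2-yl trifluoromethanesulfonate | C=C(OS(=O)(=O)C(F)(F)F)CC/C=C(\C)CC/C=C(\C)CCC=C(C)C | intermediate
4 | triphenyl[(5E,9E)-6,10,14-trimethylpentadeca-1,5,9,13-tetraen-2-yl]phosphonium trifluoromethanesulfonate | C=C(CC/C=C(\C)CC/C=C(\C)CCC=C(C)C)[P+](c1ccccc1)(c1ccccc1)c1ccccc1.[O-]S(=O)(=O)C(F)(F)F | intermediate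
5 | 3-[(tert-butyldimethylsilyl)oxy]propanal | O=CCCO[Si](C)(C)C(C)(C)C | starting material
6 | 1,1,1,3,3,3-hexafluoropropan-2-yl prop-2-enoate | C=CC(=O)OC(C(F)(F)F)C(F)(F)F | starting material
7 | 1,1,1,3,3,3-hexafluoropropan-2-yl (3R)-5-[(tert-butyldimethylsilyl)oxy]-3-hydroxy-2-methylidenepentanoate | C=C(C(=O)OC(C(F)(F)F)C(F)(F)F)[C@H](O)CCO[Si](C)(C)C(C)(C)C | intermediate
8 | methyl (3R)-5-[(tert-butyldimethylsilyl)oxy]-3-hydroxy-2-methylidenepentanoate | C=C(C(=O)OC)[C@H](O)CCO[Si](C)(C)C(C)(C)C | intermediate
9 | methyl (3R)-3,5-dihydroxy-2-methylidenepentanoate | C=C(C(=O)OC)[C@H](O)CCO | intermediate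
10 | methyl (3R)-3-hydroxy-2-methylidene-5-oxopentanoate | C=C(C(=O)OC)[C@H](O)CC=O | intermediate
11 | sodium (3R)-1-methoxy-2-methylidene-1,5-dioxopentan-3-olate | C=C(C(=O)OC)[C@H]([O-])CC=O.[Na+] | intermediate
12 | methyl (3R)-2-methylidene-5-oxo-3-{[(5E,9E)-6,10,14-trimethyl-2-(triphenyl-λ5-phosphanylidene)pentadeca-5,9,13-trien-1-yl]oxy}pentanoate | C=C(C(=O)OC)[C@H](OCC(CC/C=C(\C)CC/C=C(\C)CCC=C(C)C)=P(c1ccccc1)(c1ccccc1)c1ccccc1)CC=O | intermediate
13 | methyl 2-[(4R)-8,8,8-triphenyl-1-[(3E,7E)-4,8,12-trimethyltrideca-3,7,11-trien-1-yl]-3,7-dioxa-8λ5-phosphabicyclo[4.2.0]octan-4-yl]prop-2-enoate (cis-fused oxaphosphetane, ring-fusion centres transient) | C=C(C(=O)OC)[C@H]1CC2OP(c3ccccc3)(c3ccccc3)(c3ccccc3)C2(CC/C=C(\C)CC/C=C(\C)CCC=C(C)C)CO1 | intermediate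
14 | methyl 2-[(2R)-5-[(3E,7E)-4,8,12-trimethyltrideca-3,7,11-trien-1-yl]-3,6-dihydro-2H-pyran-2-yl]prop-2-enoate | C=C(C(=O)OC)[C@H]1CC=C(CC/C=C(\C)CC/C=C(\C)CCC=C(C)C)CO1 | intermediate
15 | lithium 2-[(2R)-5-[(3E,7E)-4,8,12-trimethyltrideca-3,7,11-trien-1-yl]-3,6-dihydro-2H-pyran-2-yl]prop-2-enoate | C=C(C(=O)[O-])[C@H]1CC=C(CC/C=C(\C)CC/C=C(\C)CCC=C(C)C)CO1.[Li+] | intermediate
16 | 2-[(2R)-5-[(3E,7E)-4,8,12-trimethyltrideca-3,7,11-trien-1-yl]-3,6-dihydro-2H-pyran-2-yl]prop-2-enoic acid | C=C(C(=O)O)[C@H]1CC=C(CC/C=C(\C)CC/C=C(\C)CCC=C(C)C)CO1 | target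

**Count**

Total step count: 8 (steps 1–2 and 3–6 in parallel, then 7 and 8).
Longest linear sequence: 6 steps (steps 3 to 8).

**Steps most likely to fail**

1. Step 7.
 - What may go wrong: retro-aldol cleavage or dehydration of the alkoxide of the β-hydroxy aldehyde may outrun conjugate addition to the α-branched vinylphosphonium salt. Alternatively the ylide may enolise the aldehyde, after which the β-alkoxy group is expelled.
 - Fallback (stepwise ether formation and ring-closing olefin metathesis, in which no base meets the hydroxy aldehyde): it sets out from 10 and 3 and comes back at 14. Aldehyde-selective, non-basic Takai methylenation of 10 (CH2I2, Zn, Ti(OiPr)4, THF) should give methyl (3R)-3-hydroxy-2-methylidenehex-5-enoate F1. In parallel, Stille coupling of 3 with Bu3SnCH2OH (Pd(PPh3)4, LiCl, dioxane, 90 °C) should give (5E,9E)-6,10,14-trimethyl-2-methylidenepentadeca-5,9,13-trien-1-ol F2. An Appel reaction (CBr4, PPh3, CH2Cl2, 0 °C) should turn it into (5E,9E)-2-(bromomethyl)-6,10,14-trimethylpentadeca-1,5,9,13-tetraene F3. Ag2O-mediated O-alkylation of F1 with F3 (Et2O, dark, rt) should give methyl (3R)-2-methylidene-3-{[(5E,9E)-6,10,14-trimethyl-2-methylidenepentadeca-5,9,13-trien-1-yl]oxy}hex-5-enoate F4. Ring-closing metathesis (second-generation Grubbs catalyst, CH2Cl2, 40 °C) between the monosubstituted vinyl group and the 1,1-disubstituted allyl ether olefin, the only pair that closes an unstrained ring with a trisubstituted olefin, should then give 14 with loss of ethylene.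

2. Step 6.
 - What may go wrong: loss of chemoselectivity between the two hydroxyls, over-oxidation, or dehydration of the β-hydroxy aldehyde promoted by the acetic acid formed during the oxidation.
 - Fallback (differentiation by protecting groups instead of by reagent selectivity): it sets out from 9 and comes back at 10. Bis-silylation (Et3SiCl, imidazole, DMF) should give methyl (3R)-2-methylidene-3,5-bis[(triethylsilyl)oxy]pentanoate F5. Swern conditions ((COCl)2, DMSO, CH2Cl2, −78 → −30 °C, then Et3N) are known to convert a primary triethylsilyl ether directly into the aldehyde while a secondary one stays, which should give methyl (3R)-2-methylidene-5-oxo-3-[(triethylsilyl)oxy]pentanoate F6. Buffered HF·pyridine (THF, 0 °C) should then free the secondary hydroxyl to give 10, used at once.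

3. Step 3.
 - What may go wrong: slow turnover with the unbranched aldehyde, amine-induced β-elimination of its silyloxy group, diversion of material into the dioxanone side path, and insufficient facial selectivity.
 - Fallback (stereocentre by asymmetric ketone hydrogenation, acrylate methylene installed afterwards): it sets out from 5 and comes back at 8. Roskamp homologation of 5 with methyl diazoacetate (SnCl2 cat., CH2Cl2) should give methyl 5-[(tert-butyldimethylsilyl)oxy]-3-oxopentanoate F7. Noyori hydrogenation (H2, RuCl2[(R)-BINAP], MeOH) should give methyl (3R)-5-[(tert-butyldimethylsilyl)oxy]-3-hydroxypentanoate F8, the sense that (R)-BINAP gives with simple β-keto esters. Fráter–Seebach dianion formation (LiN(iPr)2, 2.2 equiv, THF, −78 → −20 °C) and trapping with Eschenmoser's salt should give methyl (2R,3R)-5-[(tert-butyldimethylsilyl)oxy]-2-[(dimethylamino)methyl]-3-hydroxypentanoate F9 (anti; the C2 centre is lost again). Quaternisation with MeI should give [(2R,3R)-5-[(tert-butyldimethylsilyl)oxy]-3-hydroxy-2-(methoxycarbonyl)pentyl]trimethylammonium iodide F10, and elimination with aqueous NaHCO3/CH2Cl2 should give 8.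

**Further compounds**

F1 | step 7 | methyl (3R)-3-hydroxy-2-methylidenehex-5-enoate | C=C(C(=O)OC)[C@H](O)CC=C
F2 | step 7 | (5E,9E)-6,10,14-trimethyl-2-methylidenepentadeca-5,9,13-trien-1-ol | C=C(CO)CC/C=C(\C)CC/C=C(\C)CCC=C(C)C
F3 | step 7 | (5E,9E)-2-(bromomethyl)-6,10,14-trimethylpentadeca-1,5,9,13-tetraene | C=C(CBr)CC/C=C(\C)CC/C=C(\C)CCC=C(C)C
F4 | step 7 | methyl (3R)-2-methylidene-3-{[(5E,9E)-6,10,14-trimethyl-2-methylidenepentadeca-5,9,13-trien-1-yl]oxy}hex-5-enoate | C=C(C(=O)OC)[C@H](OCC(=C)CC/C=C(\C)CC/C=C(\C)CCC=C(C)C)CC=C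
F5 | step 6 | methyl (3R)-2-methylidene-3,5-bis[(triethylsilyl)oxy]pentanoate | C=C(C(=O)OC)[C@H](O[Si](CC)(CC)CC)CCO[Si](CC)(CC)CC
F6 | step 6 | methyl (3R)-2-methylidene-5-oxo-3-[(triethylsilyl)oxy]pentanoate | C=C(C(=O)OC)[C@H](O[Si](CC)(CC)CC)CC=O
F7 | step 3 | methyl 5-[(tert-butyldimethylsilyl)oxy]-3-oxopentanoate | COC(=O)CC(=O)CCO[Si](C)(C)C(C)(C)C
F8 | step 3 | methyl (3R)-5-[(tert-butyldimethylsilyl)oxy]-3-hydroxypentanoate | COC(=O)C[C@H](O)CCO[Si](C)(C)C(C)(C)C
F9 | step 3 | methyl (2R,3R)-5-[(tert-butyldimethylsilyl)oxy]-2-[(dimethylamino)methyl]-3-hydroxypentanoate | COC(=O)[C@H](CN(C)C)[C@H](O)CCO[Si](C)(C)C(C)(C)C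
F10 | step 3 | [(2R,3R)-5-[(tert-butyldimethylsilyl)oxy]-3-hydroxy-2-(methoxycarbonyl)pentyl]trimethylammonium iodide | COC(=O)[C@H](C[N+](C)(C)C)[C@H](O)CCO[Si](C)(C)C(C)(C)C.[I-]
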